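## Structural features

The target is an isoflavone: a benzene ring (ring A) fused to a 4-pyranone (ring C; O1, C2, C3, C4, C4a, C8a), with a second benzene ring (ring B) attached through the C3–C1' single bond. Ring A carries one substituent, the 3-methylbut-2-enyl (prenyl) ether on O7, and ring B carries methoxy groups on the adjacent carbons C3' and C4'. The molecule is achiral: there is no stereocentre, and the prenyl double bond ends in two identical methyl groups, so no alkene geometry has to be set. Two parts are fragile. The prenyl aryl ether is cleaved or rearranged by protic and Lewis acids and is attacked by iodine and by quinone oxidants. C2 of the pyranone is a vinylogous ester carbon that adds amines, alkoxides and fluoride and then lets ring C open, and it is more electrophilic still in 3-iodo- and 3-alkynylchromones. The real difficulty is therefore the order of events: the C3 aryl unit must be made and the labile prenyl group brought in without one harming the other. The key step uses the fact that ring B is a 1,2-dimethoxybenzene with one further substituent: C2', C3', C4' and C5', with both methoxy groups, map onto a C2-symmetric 2,3-dioxygenated butadiene, and C1' and C6' onto the two carbons of an ethynyl group on C3.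

## Logic of the disconnections

**13 ⇒ 10 + 11.** The O7–CH2 bond of the prenyl ether is cut first, and the oxygen is taken back to its ester. The prenyl ether is the one group that would not survive iodine, a zinc Lewis acid or a quinone oxidant, so it must come last. This removes the only labile function from all earlier intermediates; the free phenol 12 is only a transient link. The forward step must unmask the phenoxide and alkylate it on oxygen under a base mild enough to leave ring C closed.

**10 ⇒ 9.** No skeletal bond is cut; two hydrogens are put back on ring B, turning the arene into a 1,4-cyclohexadiene with CH2 groups at C2' and C5'. This reveals ring B as the adduct of a diene and an alkyne. The forward dehydrogenation must be fast and must take place before the two enol ethers of 9 can hydrolyse.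

**9 ⇒ 7 + 8.** The C1'–C2' and C5'–C6' bonds are cut. The adjacent methoxy groups sit exactly on the two inner carbons of a symmetric diene, so there is no regiochemical question and no aryl–heteroaryl coupling is needed. Ring B is reduced to a four-carbon and a two-carbon fragment. The forward step needs a catalyst that joins an electronically unbiased terminal alkyne to an electron-rich diene and leaves the C2=C3 bond of the chromone alone.

**7 ⇒ 6 ⇒ 4 + 5.** The C3–C(sp) bond is cut, after the silyl cap is put back on the alkyne terminus. A vinylic iodide at C3 is the natural partner for an sp2–sp coupling, and the cap prevents double coupling. The coupling needs a base that cannot add to C2, and the silyl group must be removed without a free nucleophile or base.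

**4 ⇒ 3.** The O1–C2 bond and the C3–I bond are cut together. One electrophilic cyclisation then closes ring C and places the halogen exactly where the alkyne is needed. The electrophile must attack the enaminone α-carbon rather than ring A, which the electron-withdrawing ester on O7 favours.

**3 ⇒ 2.** The bond between C3 and the one-carbon unit that becomes C2 is cut, leading back to the methyl ketone. The oxygen at C7 must be masked, because a free phenol there would be O-methylated by the amide acetal, and the mask must survive the methanol set free.

**2 ⇒ 1.** The acyl–O bond of the ester is cut. The forward acylation must choose the free 4-hydroxyl over the 2-hydroxyl, which is hydrogen-bonded to the ketone.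

## Other disconnections considered

**Alternative 1:** This cut removes three bonds of ring C at once, C4a–C4, C3–C4 and O1–C2. The pieces are 4-iodobenzene-1,3-diol A1, carbon monoxide A2 (the C4 carbonyl) and the enamine 4-[(E)-2-(3,4-dimethoxyphenyl)ethenyl]morpholine A3, which supplies C2, C3 and all of ring B.

- Forward key step: zerovalent palladium, formed from Pd(OAc)2 and Xantphos, would insert into the C–I bond of A1 and take up A2. The aroylpalladium species would acylate the β-carbon of A3. The hydroxyl ortho to the new ketone would then add to the aminomethylene carbon and expel the amine, giving 3-(3,4-dimethoxyphenyl)-7-hydroxy-4H-chromen-4-one A4. A4 is the same phenol as 12 and needs only O-prenylation.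
- In its favour: it is convergent, needs no protecting group, and brings ring B in ready-made with both methoxy groups.
- Against it here: the acylpalladium intermediate must choose a carbon nucleophile while two free phenols and, after the first turnover, a liberated secondary amine are present. Ester formation and aminocarbonylation are the expected competitors. A3 and its parent aldehyde are prone to hydrolysis and self-condensation, and a toxic gas has to be handled.
- Comparison: on structure it forms ring C last from two intact arenes, whereas the chosen plan forms ring B last on an intact chromone. On mechanism it depends on nucleophile selectivity at an acyl–metal bond, whereas the chosen plan depends only on which π-system binds cobalt. On step economy it is clearly better, about three operations against eight. It is equal in keeping the prenyl group to the end and in having no stereochemical issue.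

**Alternative 2:** This cut removes only the C2=C3 double bond. The precursor is the racemic diene 1-[4-(tert-butyldimethylsilyloxy)-2-(ethenyloxy)phenyl]-2-(3,4-dimethoxyphenyl)prop-2-en-1-ol A5, an aryl vinyl ether that carries a 1-arylvinyl carbinol.

- Forward key step: ring-closing metathesis with the second-generation Grubbs catalyst would give (±)-7-(tert-butyldimethylsilyloxy)-3-(3,4-dimethoxyphenyl)-4H-chromen-4-ol A6. Oxidation of the carbinol (for example with MnO2) would give the chromone A7, and desilylation would lead to A4 and then the target.
- In its favour: the ring closure is regiochemically unambiguous and six-membered. Ring B is attached by carbonyl addition rather than by cross-coupling. The carbinol stereocentre is of no consequence because it is oxidised away.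
- Against it here: both alkenes are poor metathesis partners. The vinyl ether gives a stabilised alkoxycarbene on ruthenium, and the other alkene is 1,1-disubstituted and conjugated to an electron-rich arene. A6 is a doubly activated allylic and benzylic alcohol, which should ionise easily to a benzopyrylium ion. The plan also needs a phenol O-vinylation, a 1-arylvinyl organometallic, an extra oxidation and a protecting-group change.
- Comparison: on structure it is equal to the chosen plan in avoiding an aryl–heteroaryl coupling and in leaving the prenyl ether to the end. On mechanism both rest on a catalytic carbon–carbon bond formation at neutral pH, but here the catalyst must turn over on deactivated alkenes, whereas the cobalt step uses the most reactive π-system in its substrate. On step economy it is no shorter, about nine operations against eight. It is better in one respect: no intermediate has the high electrophilicity of the 3-alkynylchromone 7.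

**Alternative 3:** This cut removes the C4–C4a and O1–C2 bonds and takes ring A back to a non-aromatic ring. The pieces are 3-ethoxycyclohex-2-en-1-one A8 and (Z)-2-(3,4-dimethoxyphenyl)-3-methoxyacryloyl chloride A9.

- Forward key step: LiN(iPr)2 would deprotonate A8 at the α'-carbon (the future C4a), and C-acylation by A9 would give a 1,3-diketone. Its enol oxygen would add to the methoxymethylene carbon and displace the methoxy group, closing ring C to 3-(3,4-dimethoxyphenyl)-7-ethoxy-5,6-dihydro-4H-chromen-4-one A10. Direct dehydrogenation would give the 7-ethoxy isoflavone A11, whose ethyl ether cannot be removed selectively beside two methyl ethers. A10 would therefore have to be hydrolysed at its enol ether before dehydrogenation, giving A4, which is then prenylated.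
- In its favour: no transition metal and no halogenated intermediate is needed. The oxygen at C7 and the unsubstituted C5 are fixed by the choice of A8, and both building blocks are cheap in principle.
- Against it here: kinetic enolates tend to react with acid chlorides on oxygen. The diketone product is more acidic than A8 and consumes base. A9 needs about four steps of its own, and the ethoxy group forces the hydrolysis detour.
- Comparison: on structure it is the mirror image of the chosen plan, building rings C and A around a finished ring B, where the chosen plan builds ring B on finished rings A and C. On mechanism it is equal in concept, since both make an arene late by dehydrogenation, but the dehydrogenation here meets a less activated ring beside an electron-rich ring B. On step economy it is about equal, seven to eight operations. It is better in using no precious metal and in avoiding iodochromone intermediates. The chosen plan is better in the chemoselectivity of its bond-forming step.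

Key step: step 6

Remark on the chemistry: the atom mapping of ring B (C2' to C5' from the diene, C1' and C6' from the alkyne) and all structures were re-derived and found consistent, so none is altered. The pivalate on O7 is kept through the key step and the prenyl group is attached last, because a prenyl aryl ether would otherwise have to pass iodine, ZnI2 and DDQ.

## Route

Step 1
Reactants: 1 2,4-dihydroxyacetophenone
Product: 2 4-acetyl-3-hydroxyphenyl pivalate
Conditions: pivaloyl chloride (1.05 equiv), Et3N (1.2 equiv), CH2Cl2, 0 °C
Reagents that add atoms: pivaloyl chloride, CC(C)(C)C(=O)Cl
Why: O-acylation of a phenol with an acyl chloride; the 2-hydroxyl is held in a hydrogen bond to the acetyl carbonyl and is hindered, so one equivalent of the bulky acyl chloride should acylate only the 4-hydroxyl.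

Step 2
Reactants: 2 4-acetyl-3-hydroxyphenyl pivalate
Product: 3 4-[(2E)-3-(dimethylamino)prop-2-enoyl]-3-hydroxyphenyl pivalate
Conditions: N,N-dimethylformamide dimethyl acetal (1.5 equiv), toluene, 85 °C
Reagents that add atoms: N,N-dimethylformamide dimethyl acetal, COC(OC)N(C)C
Why: Condensation of the methyl ketone with the amide acetal (enaminone formation) should give the thermodynamically preferred E push–pull alkene; with the 4-oxygen acylated no phenol O-methylation can occur there, and the hindered pivalate is expected to resist the methanol set free.

Step 3
Reactants: 3 4-[(2E)-3-(dimethylamino)prop-2-enoyl]-3-hydroxyphenyl pivalate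
Product: 4 3-iodo-4-oxo-4H-chromen-7-yl pivalate
Conditions: I2 (1.5 equiv), CHCl3, rt; aq. Na2S2O3 work-up
Reagents that add atoms: iodine, II
Why: Iodine-induced cyclisation of a 2-hydroxyaryl enaminone: iodination at the α-carbon gives an iminium ion, the phenol adds to it (6-endo closure of ring C) and dimethylamine is lost; the amine is trapped as its hydroiodide and so cannot attack the pivalate.

Step 4
Reactants: 4 3-iodo-4-oxo-4H-chromen-7-yl pivalate; 5 ethynyltrimethylsilane
Product: 6 4-oxo-3-[(trimethylsilyl)ethynyl]-4H-chromen-7-yl pivalate
Conditions: PdCl2(PPh3)2 (3 mol%), CuI (5 mol%), Et3N (2 equiv), THF, rt, argon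
Reagents that add atoms: none
Why: Sonogashira coupling at the vinylic C3–I bond; a tertiary amine is used because primary and secondary amines add to C2 and open the pyranone, and room temperature under argon limits alkyne homocoupling.

Step 5
Reactants: 6 4-oxo-3-[(trimethylsilyl)ethynyl]-4H-chromen-7-yl pivalate
Product: 7 3-ethynyl-4-oxo-4H-chromen-7-yl pivalate
Conditions: Bu4NF (1.1 equiv), AcOH (1.3 equiv), THF, −20 to 0 °C
Reagents that add atoms: none
Why: Fluoride-induced protodesilylation of the alkynylsilane; buffering with acetic acid keeps the medium non-basic, so neither the aryl pivalate nor the electrophilic C2 of the 3-alkynylchromone should be attacked, and the acetylide is protonated as it forms.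

Step 6
Reactants: 7 3-ethynyl-4-oxo-4H-chromen-7-yl pivalate; 8 2,3-dimethoxy-1,3-butadiene
Product: 9 3-(4,5-dimethoxycyclohexa-1,4-dien-1-yl)-4-oxo-4H-chromen-7-yl pivalate
Conditions: CoBr2(dppe) (10 mol%), Zn powder (20 mol%), ZnI2 (20 mol%), 8 (2 equiv), CH2Cl2, rt; filtration through basic alumina, volatiles removed in vacuo, crude used at once
Reagents that add atoms: none
Why: Zn reduces CoBr2(dppe) to monovalent cobalt and ZnI2 abstracts bromide, so that a cationic cobalt–dppe fragment binds the s-cis diene 8 and the terminal alkyne of 7 side by side. Oxidative coupling of the two ligands gives a cobaltacycle (an allyl-cobaltacyclopentene in equilibrium with the cobaltacycloheptadiene) that already holds one of the two new bonds, C1'–C2' or C5'–C6'; reductive elimination forms the other, releases the 1,4-cyclohexadiene and returns monovalent cobalt. The closest known reaction type is the cobalt-catalysed neutral Diels–Alder reaction of non-activated terminal alkynes with 2,3-disubstituted 1,3-butadienes. Ring B thus closes as a six-membered carbocycle in a formal intermolecular [4+2] annulation, the ring-closing event being C–C reductive elimination from the seven-membered metallacycle rather than a concerted pericyclic step. No stereocentre is formed, because both new sp3 carbons are CH2 groups, and the C2-symmetric diene makes the two possible orientations identical, so no regiochemistry arises. The selectivity needed is chemoselectivity: for the alkyne over the C2=C3 bond of the chromone, for cross-reaction over alkyne cyclotrimerisation, and against Lewis-acid damage to the enol ethers. The first is secured by the substrate, since only the unhindered terminal alkyne can take the coordination site beside the diene while the trisubstituted, oxygen-bearing C2=C3 bond is a poor ligand; the second by the excess of 8; the third by the low loading of ZnI2 and by the absence of a free phenol or a prenyl ether in 7.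

Step 7
Reactants: 9 3-(4,5-dimethoxycyclohexa-1,4-dien-1-yl)-4-oxo-4H-chromen-7-yl pivalate
Product: 10 3-(3,4-dimethoxyphenyl)-4-oxo-4H-chromen-7-yl pivalate
Conditions: DDQ (1.1 equiv), toluene, rt
Reagents that add atoms: none
Why: Dehydrogenation of a 1,4-cyclohexadiene by DDQ (hydride abstraction from an allylic CH2, then proton loss); the electron-rich bis(enol ether) should react fast at room temperature, and the chromone, the pivalate and the new veratrole ring are inert to about one equivalent of the quinone under anhydrous conditions.

Step 8
Reactants: 10 3-(3,4-dimethoxyphenyl)-4-oxo-4H-chromen-7-yl pivalate; 11 prenyl bromide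
Product: 13 7-prenyloxy-3',4'-dimethoxyisoflavone, via 7-hydroxy-3',4'-dimethoxyisoflavone 12 (not isolated)
Conditions: K2CO3 (3 equiv), MeOH, rt; evaporation; then 11 (1.3 equiv), DMF, rt
Reagents that add atoms: none
Why: Carbonate-mediated methanolysis of the aryl ester (transesterification) frees the potassium phenoxide; after removal of methanol and methyl pivalate it undergoes Williamson O-alkylation (SN2) with the primary allylic bromide in DMF, so the prenyl ether never meets iodine, ZnI2 or DDQ.

## Compound list

1 | 2,4-dihydroxyacetophenone | CC(=O)c1ccc(O)cc1O | starting material
2 | 4-acetyl-3-hydroxyphenyl pivalate | CC(=O)c1ccc(OC(=O)C(C)(C)C)cc1O | intermediate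
3 | 4-[(2E)-3-(dimethylamino)prop-2-enoyl]-3-hydroxyphenyl pivalate | CN(C)/C=C/C(=O)c1ccc(OC(=O)C(C)(C)C)cc1O | intermediate
4 | 3-iodo-4-oxo-4H-chromen-7-yl pivalate | Ic1coc2cc(OC(=O)C(C)(C)C)ccc2c1=O | intermediate
5 | ethynyltrimethylsilane | C#C[Si](C)(C)C | starting material
6 | 4-oxo-3-[(trimethylsilyl)ethynyl]-4H-chromen-7-yl pivalate | C[Si](C)(C)C#Cc1coc2cc(OC(=O)C(C)(C)C)ccc2c1=O | intermediate
7 | 3-ethynyl-4-oxo-4H-chromen-7-yl pivalate | C#Cc1coc2cc(OC(=O)C(C)(C)C)ccc2c1=O | intermediate
8 | 2,3-dimethoxy-1,3-butadiene | COC(=C)C(=C)OC | starting material
9 | 3-(4,5-dimethoxycyclohexa-1,4-dien-1-yl)-4-oxo-4H-chromen-7-yl pivalate | COC1=C(OC)CC(=CC1)c1coc2cc(OC(=O)C(C)(C)C)ccc2c1=O | intermediate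
10 | 3-(3,4-dimethoxyphenyl)-4-oxo-4H-chromen-7-yl pivalate | COc1ccc(-c2coc3cc(OC(=O)C(C)(C)C)ccc3c2=O)cc1OC | intermediate
11 | prenyl bromide (1-bromo-3-methylbut-2-ene) | CC(C)=CCBr | starting material
12 | 7-hydroxy-3',4'-dimethoxyisoflavone (3-(3,4-dimethoxyphenyl)-7-hydroxy-4H-chromen-4-one; formed as its potassium salt) | COc1ccc(-c2coc3cc(O)ccc3c2=O)cc1OC | intermediate
13 | 7-prenyloxy-3',4'-dimethoxyisoflavone (3-(3,4-dimethoxyphenyl)-7-[(3-methylbut-2-en-1-yl)oxy]-4H-chromen-4-one; achiral) | COc1ccc(-c2coc3cc(OCC=C(C)C)ccc3c2=O)cc1OC | target

## Step count and least certain steps

Total step count: 8. Longest linear sequence: 8 steps, from 1 to 13. Compounds 5, 8 and 11 are bought and enter at steps 4, 6 and 8.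

**Step 6 (key step).** Three processes could defeat it:
- cobalt-mediated cyclotrimerisation or oligomerisation of the terminal alkyne instead of cross-reaction;
- ZnI2-promoted conjugate addition of the electron-rich diene to C2 of the 3-alkynylchromone, or cationic polymerisation of the diene;
- hydrolysis of the two enol ethers of the adduct during work-up, before dehydrogenation.

Fallback: ring B is brought in as a finished arene. Starting from 4, Suzuki–Miyaura coupling with (3,4-dimethoxyphenyl)boronic acid [Pd(PPh3)4, K3PO4, 1,2-dimethoxyethane/water, 80 °C] should give 10, where the route is rejoined. Any 12 formed by partial ester hydrolysis enters step 8 just as well. No compound outside the list arises (entry F0).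

**Step 5.** The 3-alkynylchromone is a strong acceptor at C2. Likely failures are conjugate addition of fluoride or acetate followed by opening of ring C, fluoride-induced loss of the pivalate, and base-triggered oligomerisation of the freed alkyne. Fallback: the silyl group is avoided altogether. Starting from 4, Stille coupling with ethynyltributylstannane [Pd(PPh3)4, toluene, 80 °C] should give 7 directly under neutral conditions, where the route is rejoined. No compound outside the list arises (entry F0).

**Step 2.** At 85 °C the methanol and methoxide from the amide acetal could transesterify the aryl pivalate, and the freed phenoxide would then be O-methylated irreversibly by the acetal. Fallback: an acetal ether carries the oxygen through the ring-forming steps and the ester is put on afterwards. Starting from 1: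
- 4-O-methoxymethylation (chloromethyl methyl ether, iPr2NEt, CH2Cl2, 0 °C) gives 1-[2-hydroxy-4-(methoxymethoxy)phenyl]ethan-1-one F1;
- the amide acetal (toluene, 85 °C) gives (2E)-3-(dimethylamino)-1-[2-hydroxy-4-(methoxymethoxy)phenyl]prop-2-en-1-one F2;
- I2 in CHCl3 gives 3-iodo-7-(methoxymethoxy)-4H-chromen-4-one F3;
- HCl in methanol frees 7-hydroxy-3-iodo-4H-chromen-4-one F4;
- pivaloyl chloride and Et3N in CH2Cl2 convert it into 4, where the route is rejoined.

## Further compounds

F0 | step 6 | none | none
F0 | step 5 | none | none
F1 | step 2 | 1-[2-hydroxy-4-(methoxymethoxy)phenyl]ethan-1-one | CC(=O)c1ccc(OCOC)cc1O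
F2 | step 2 | (2E)-3-(dimethylamino)-1-[2-hydroxy-4-(methoxymethoxy)phenyl]prop-2-en-1-one | CN(C)/C=C/C(=O)c1ccc(OCOC)cc1O
F3 | step 2 | 3-iodo-7-(methoxymethoxy)-4H-chromen-4-one | COCOc1ccc2c(c1)occ(I)c2=O
F4 | step 2 | 7-hydroxy-3-iodo-4H-chromen-4-one | Oc1ccc2c(c1)occ(I)c2=O
A1 | alternative 1 | 4-iodobenzene-1,3-diol | Oc1ccc(I)c(O)c1
A2 | alternative 1 | carbon monoxide | [C-]#[O+]
A3 | alternative 1 | 4-[(E)-2-(3,4-dimethoxyphenyl)ethenyl]morpholine | COc1ccc(/C=C/N2CCOCC2)cc1OC
A4 | alternative 1 | 3-(3,4-dimethoxyphenyl)-7-hydroxy-4H-chromen-4-one | COc1ccc(-c2coc3cc(O)ccc3c2=O)cc1OC
A5 | alternative 2 | 1-[4-(tert-butyldimethylsilyloxy)-2-(ethenyloxy)phenyl]-2-(3,4-dimethoxyphenyl)prop-2-en-1-ol (racemic) | C=COc1cc(O[Si](C)(C)C(C)(C)C)ccc1C(O)C(=C)c1ccc(OC)c(OC)c1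
A6 | alternative 2 | (±)-7-(tert-butyldimethylsilyloxy)-3-(3,4-dimethoxyphenyl)-4H-chromen-4-ol (racemic) | COc1ccc(cc1OC)C1=COc2cc(O[Si](C)(C)C(C)(C)C)ccc2C1O
A7 | alternative 2 | 7-(tert-butyldimethylsilyloxy)-3-(3,4-dimethoxyphenyl)-4H-chromen-4-one | COc1ccc(-c2coc3cc(O[Si](C)(C)C(C)(C)C)ccc3c2=O)cc1OC
A8 | alternative 3 | 3-ethoxycyclohex-2-en-1-one | CCOC1=CC(=O)CCC1
A9 | alternative 3 | (Z)-2-(3,4-dimethoxyphenyl)-3-methoxyacryloyl chloride | CO/C=C(\C(=O)Cl)c1ccc(OC)c(OC)c1
A10 | alternative 3 | 3-(3,4-dimethoxyphenyl)-7-ethoxy-5,6-dihydro-4H-chromen-4-one | CCOC1=CC2=C(CC1)C(=O)C(=CO2)c1ccc(OC)c(OC)c1
A11 | alternative 3 | 3-(3,4-dimethoxyphenyl)-7-ethoxy-4H-chromen-4-one | CCOc1ccc2c(c1)occ(-c1ccc(OC)c(OC)c1)c2=O
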